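## Retrosynthetic overview

1. Oxolane numbering used throughout: O1, C2 (4-hydroxyphenyl), C3 (2,4-dihydroxybenzoyl), C4 (4-hydroxybenzyl), C5 (2,4-dihydroxyphenyl). The target is 2S,3S,4S,5R, that is 2,3-trans, 3,4-trans and 4,5-cis.
2. Feature exploited: the 2-OH of the C5 aryl ring and the benzylic CH2 on C4 lie on the same oxolane face. Joining that oxygen to that carbon folds the target into a 2-(4-hydroxyphenyl)chroman whose C3–C4 bond is the oxolane C4–C5 bond, a cis-fused furo[3,2-c]chromene whose pyran ring is sacrificial.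
3. Last disconnections: reductive cleavage of the pyran O–CH(aryl) bond through the para-quinone methide of its 4-hydroxyphenyl group. Before that come debenzylation and convex-face conjugate reduction of C2=C3 with equilibration of C3.
4. Key disconnection: C3–C4 and C5–O1 of the dihydrofuran, formed in one anodic radical–polar (3+2) annulation. The partners are a 1,3-diaryl-1,3-diketone (Claisen condensation) and an (S)-flav-3-ene (asymmetric arylation of a chromone, reduction, dehydration).
5. Ring order: pyran ring (present in the chromone, made stereogenic by the arylation), then oxolane (annulation), then pyran ring opened again (last step).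

Key step: step 7

Assumption: the sense of induction in step 2 is extrapolated from cyclic enones, where the (S)-ligand delivers the aryl group to the face that corresponds to an (R)-flavanone. The (R)-ligand is therefore specified, and its antipode would be used if a rotation check showed the opposite sense.

Numbering note: tricyclic compounds are named as furo[3,2-c]chromenes. O1, C2 and C3 are as in the oxolane, C3a is oxolane C4, C4 is the sacrificial benzylic carbon, O5 is the sacrificial ether oxygen, and C9b is oxolane C5.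

## Route

Step 1
Reactants: 1 7-hydroxychromone (7-hydroxy-4H-chromen-4-one)
Product: 2 7-(benzyloxy)-4H-chromen-4-one
Conditions: BnBr, K2CO3, acetone, reflux
Reagents that add atoms: benzyl bromide, BrCc1ccccc1
Why: Williamson ether synthesis on the acidic 7-phenol, with a carbonate base that is too weakly nucleophilic to open the pyrone ring.

Step 2
Reactants: 2 7-(benzyloxy)-4H-chromen-4-one; 3 4-(benzyloxy)phenylboronic acid
Product: 4 (2S)-7-(benzyloxy)-2-[4-(benzyloxy)phenyl]-2,3-dihydro-4H-chromen-4-one
Conditions: Pd(OCOCF3)2 (5 mol %), (R)-t-BuPyOx [(R)-4-tert-butyl-2-(pyridin-2-yl)-4,5-dihydrooxazole] (6 mol %), NH4PF6 (30 mol %), H2O (5 equiv), ClCH2CH2Cl, 60 °C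
Reagents that add atoms: none
Why: Palladium-catalysed asymmetric conjugate addition of an arylboronic acid to a chromone, in which the tert-butyl group of the pyridinooxazoline blocks one face during migratory insertion of the aryl complex of divalent palladium into C2=C3, setting C2, and water protonates the palladium enolate.

Step 3
Reactants: 4 (2S)-7-(benzyloxy)-2-[4-(benzyloxy)phenyl]-2,3-dihydro-4H-chromen-4-one
Product: 5 (2S,4S)-7-(benzyloxy)-2-[4-(benzyloxy)phenyl]chroman-4-ol (2,4-cis)
Conditions: NaBH4, THF–MeOH, 0 °C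
Reagents that add atoms: none
Why: Borohydride 1,2-reduction of a flavanone, which should give the 2,4-cis alcohol by hydride attack on the half-chair with the 2-aryl group equatorial; the carbinol centre is erased in step 4, and the low temperature keeps C2 safe from retro-oxa-Michael racemisation.

Step 4
Reactants: 5 (2S,4S)-7-(benzyloxy)-2-[4-(benzyloxy)phenyl]chroman-4-ol
Product: 7 (2S)-7-(benzyloxy)-2-[4-(benzyloxy)phenyl]-2H-chromene, via 4-mesylate 6 (not isolated)
Conditions: MsCl, Et3N, CH2Cl2, 0 °C; then DBU, 0 °C to rt, dark; filtration through basic alumina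
Reagents that add atoms: methanesulfonyl chloride, CS(=O)(=O)Cl (its atoms stay only in 6)
Why: Sulfonylation followed by base-induced 1,2-elimination of an electron-rich benzylic sulfonate, kept acid-free so that the C2–O bond is not ionised, the flavene does not disproportionate and the C2 stereocentre is untouched.

Step 5
Reactants: 8 2',4'-dihydroxyacetophenone
Product: 9 1-[2,4-bis(benzyloxy)phenyl]ethan-1-one
Conditions: BnBr (2.5 equiv), K2CO3, KI (cat.), DMF, 80 °C
Reagents that add atoms: benzyl bromide, BrCc1ccccc1
Why: Double Williamson ether synthesis, with heating in DMF to alkylate the hydrogen-bonded 2-OH as well.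

Step 6
Reactants: 9 1-[2,4-bis(benzyloxy)phenyl]ethan-1-one; 10 methyl 4-(benzyloxy)benzoate
Product: 11 1-[2,4-bis(benzyloxy)phenyl]-3-[4-(benzyloxy)phenyl]propane-1,3-dione
Conditions: NaH (2.2 equiv), THF, reflux; then 1 M HCl work-up
Reagents that add atoms: none
Why: Crossed Claisen condensation of a methyl ketone enolate with a non-enolisable benzoate, driven by irreversible deprotonation of the diketone.

Step 7
Reactants: 7 (2S)-7-(benzyloxy)-2-[4-(benzyloxy)phenyl]-2H-chromene; 11 1-[2,4-bis(benzyloxy)phenyl]-3-[4-(benzyloxy)phenyl]propane-1,3-dione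
Product: 12 [(3aR,4S,9bR)-7-(benzyloxy)-2,4-bis[4-(benzyloxy)phenyl]-3a,9b-dihydro-4H-furo[3,2-c]chromen-3-yl][2,4-bis(benzyloxy)phenyl]methanone
Conditions: undivided cell, reticulated vitreous carbon anode, Pt cathode, constant current (2.2–2.5 F/mol), Fe(C5H5)2 (20 mol %), n-Bu4NBF4 (0.1 M), 11 (1.5 equiv), THF–MeOH 4:1, 30 °C, Ar, dark
Reagents that add atoms: none
Why: Methoxide formed at the cathode deprotonates 11, [Fe(C5H5)2]+ formed at the anode oxidises the enolate to the electrophilic C3 radical, this adds to the non-benzylic alkene carbon of 7 (future C4), the resulting C5 benzylic radical with ether oxygens ortho and para is oxidised by a second [Fe(C5H5)2]+ to the cation, a carbonyl oxygen captures it, loss of the remaining C3 proton gives the enol ether, and the two protons leave as H2 at the cathode. The closest known reaction type is the oxidative radical–polar (3+2) annulation of 1,3-dicarbonyl compounds with styrenes, indene and 1,2-dihydronaphthalene to 4,5-dihydrofurans, run with Mn(OAc)3, with (NH4)2Ce(NO3)6 or at an anode, directly or through a mediator. The one new ring, the oxolane, closes in the 5-exo-trig mode, O1 attacking the C5 cation whose π-overlap with the arene lies outside the ring being formed. C4 is set by approach of the bulky radical to the alkene face anti to the neighbouring 2-aryl group of 7, the face that epoxidising and dihydroxylating reagents also choose on flav-3-enes, and C5 is set by the tether, because closure to the strained trans-fused bicycle is not competitive, as in the pterocarpans. Chemoselectivity is needed between the enolate and the easily oxidised flavene (its alkene and its doubly activated C2–H) and is secured by a mediator potential well below that of 7, by the acid-free medium, and by darkness, which prevents electrocyclic opening and racemisation of the 2H-chromene. Oxygen regioselectivity is needed between the two carbonyl groups and should favour the 4-benzyloxybenzoyl oxygen, because only the para-substituted ring can lie coplanar with the developing C2 oxocarbenium and enol ether next to the C3 acyl group, whereas the ortho-benzyloxy ring would be twisted out of conjugation.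

Step 8
Reactants: 12 [(3aR,4S,9bR)-7-(benzyloxy)-2,4-bis[4-(benzyloxy)phenyl]-3a,9b-dihydro-4H-furo[3,2-c]chromen-3-yl][2,4-bis(benzyloxy)phenyl]methanone
Product: 15 [(2S,3S,3aS,4S,9bR)-7-(benzyloxy)-2,4-bis[4-(benzyloxy)phenyl]-2,3,3a,9b-tetrahydro-4H-furo[3,2-c]chromen-3-yl][2,4-bis(benzyloxy)phenyl]methanone, via silyl enol ether 13 (not isolated), via all-cis ketone 14 (not isolated)
Conditions: (IPr)CuCl = chloro[1,3-bis(2,6-diisopropylphenyl)imidazol-2-ylidene]copper (10 mol %), NaOt-Bu (10 mol %), (EtO)2MeSiH (3 equiv), toluene, rt; then K2CO3 (cat.), MeOH–THF, 40 °C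
Reagents that add atoms: diethoxy(methyl)silane, CCO[SiH](C)OCC (its atoms stay only in 13)
Why: Carbene-ligated copper hydride conjugate reduction (known for tetrasubstituted enoates and enones and for chromones) delivers hydride to C2 from the convex face that carries H-C4 and H-C5; the enolate is held as 13, so neither β-elimination of O1 nor ketone reduction follows; carbonate methanolysis gives the kinetically protonated 14, and enolisation then equilibrates C3 to the 2,3-trans-3,4-trans ketone; Pd/H2 is avoided at this stage because C5–O1 in 12 is a benzylic vinylogous ester bond of the kind that Pd/C cleaves in pterocarpans.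

Step 9
Reactants: 15 [(2S,3S,3aS,4S,9bR)-7-(benzyloxy)-2,4-bis[4-(benzyloxy)phenyl]-2,3,3a,9b-tetrahydro-4H-furo[3,2-c]chromen-3-yl][2,4-bis(benzyloxy)phenyl]methanone
Product: 16 (2,4-dihydroxyphenyl)[(2S,3S,3aS,4S,9bR)-7-hydroxy-2,4-bis(4-hydroxyphenyl)-2,3,3a,9b-tetrahydro-4H-furo[3,2-c]chromen-3-yl]methanone
Conditions: H2 (1 atm), 10% Pd/C, pyridine (0.5 equiv), THF–MeOH, rt, stopped after uptake of five equivalents
Reagents that add atoms: none
Why: Catalytic hydrogenolysis of five aryl benzyl ethers on pyridine-moderated Pd/C, which still cleaves phenolic benzyl ethers but suppresses cleavage of benzylic alkyl ethers, so C2–O1, C5–O1 and the electron-rich hindered aryl ketone should persist, and any cleavage of the pyran O–C bond would only anticipate the last step.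

Step 10
Reactants: 16 (2,4-dihydroxyphenyl)[(2S,3S,3aS,4S,9bR)-7-hydroxy-2,4-bis(4-hydroxyphenyl)-2,3,3a,9b-tetrahydro-4H-furo[3,2-c]chromen-3-yl]methanone
Product: 18 (2,4-dihydroxyphenyl)[(2S,3S,4S,5R)-5-(2,4-dihydroxyphenyl)-4-(4-hydroxybenzyl)-2-(4-hydroxyphenyl)oxolan-3-yl]methanone, via para-quinone methide 17 (not isolated)
Conditions: NaBH4 (10 equiv), 0.2 M aq. NaOH–EtOH 1:1 (degassed), Ar, 25–35 °C; then 1 M HCl to pH 6 at 0 °C
Reagents that add atoms: none
Why: Proposed new method: in alkali the 4-hydroxyphenyl group on the sacrificial carbon is a phenoxide that expels the pyran aryloxide, the only aryloxide leaving group among the three benzylic C–O bonds (both oxolane C–O bonds would have to release an alkoxide); this gives 17, which borohydride reduces irreversibly by 1,6-hydride addition to the 4-hydroxybenzyl CH2, erasing the relay stereocentre while C2 to C5 stay untouched, and the deprotonated 2,4-dihydroxyphenyl ketone, a vinylogous carboxylate, is too electron-rich to be reduced or enolised at this temperature; the closest known reaction types are the base-induced pyran opening of 4'-hydroxyflavans (C2 epimerisation of catechin, capture of the quinone methide by thiols or sulfite) and the NaBH4 reduction of quinone methides released from 4-hydroxybenzyl alcohols and esters in alkali.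

## Compound list

1 | 7-hydroxychromone | O=c1ccoc2cc(O)ccc12 | starting material
2 | 7-(benzyloxy)-4H-chromen-4-one | O=c1ccoc2cc(OCc3ccccc3)ccc12 | intermediate
3 | 4-(benzyloxy)phenylboronic acid | OB(O)c1ccc(OCc2ccccc2)cc1 | starting material
4 | (2S)-7-(benzyloxy)-2-[4-(benzyloxy)phenyl]-2,3-dihydro-4H-chromen-4-one | O=C1C[C@@H](c2ccc(OCc3ccccc3)cc2)Oc2cc(OCc3ccccc3)ccc12 | intermediate
5 | (2S,4S)-7-(benzyloxy)-2-[4-(benzyloxy)phenyl]chroman-4-ol (2,4-cis) | O[C@H]1C[C@@H](c2ccc(OCc3ccccc3)cc2)Oc2cc(OCc3ccccc3)ccc12 | intermediate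
6 | (2S,4S)-7-(benzyloxy)-2-[4-(benzyloxy)phenyl]chroman-4-yl methanesulfonate (not isolated) | CS(=O)(=O)O[C@H]1C[C@@H](c2ccc(OCc3ccccc3)cc2)Oc2cc(OCc3ccccc3)ccc12 | intermediate
7 | (2S)-7-(benzyloxy)-2-[4-(benzyloxy)phenyl]-2H-chromene | C1=Cc2ccc(OCc3ccccc3)cc2O[C@@H]1c1ccc(OCc3ccccc3)cc1 | intermediate
8 | 2',4'-dihydroxyacetophenone | CC(=O)c1ccc(O)cc1O | starting material
9 | 1-[2,4-bis(benzyloxy)phenyl]ethan-1-one | CC(=O)c1ccc(OCc2ccccc2)cc1OCc1ccccc1 | intermediate
10 | methyl 4-(benzyloxy)benzoate | COC(=O)c1ccc(OCc2ccccc2)cc1 | starting material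
11 | 1-[2,4-bis(benzyloxy)phenyl]-3-[4-(benzyloxy)phenyl]propane-1,3-dione | O=C(CC(=O)c1ccc(OCc2ccccc2)cc1)c1ccc(OCc2ccccc2)cc1OCc1ccccc1 | intermediate
12 | [(3aR,4S,9bR)-7-(benzyloxy)-2,4-bis[4-(benzyloxy)phenyl]-3a,9b-dihydro-4H-furo[3,2-c]chromen-3-yl][2,4-bis(benzyloxy)phenyl]methanone (cis-fused; 4-aryl trans to C3) | O=C(c1ccc(OCc4ccccc4)cc1OCc4ccccc4)C1=C(c2ccc(OCc4ccccc4)cc2)O[C@H]2c3ccc(OCc4ccccc4)cc3O[C@H](c3ccc(OCc4ccccc4)cc3)[C@@H]12 | intermediate
13 | diethoxy(methyl)silyl enol ether of 15 (exocyclic C3=C(OSi)aryl alkene, geometry open; 2R,3aS,4S,9bR, spatially as in 15; not isolated) | CCO[Si](C)(OCC)OC(c1ccc(OCc4ccccc4)cc1OCc4ccccc4)=C1[C@@H](c2ccc(OCc4ccccc4)cc2)O[C@H]2c3ccc(OCc4ccccc4)cc3O[C@H](c3ccc(OCc4ccccc4)cc3)[C@@H]12 | intermediate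
14 | (2S,3R,3aS,4S,9bR) C3 epimer of 15, oxolane substituents all cis (not isolated) | O=C(c1ccc(OCc4ccccc4)cc1OCc4ccccc4)[C@H]1[C@@H](c2ccc(OCc4ccccc4)cc2)O[C@H]2c3ccc(OCc4ccccc4)cc3O[C@H](c3ccc(OCc4ccccc4)cc3)[C@@H]12 | intermediate
15 | [(2S,3S,3aS,4S,9bR)-7-(benzyloxy)-2,4-bis[4-(benzyloxy)phenyl]-2,3,3a,9b-tetrahydro-4H-furo[3,2-c]chromen-3-yl][2,4-bis(benzyloxy)phenyl]methanone | O=C(c1ccc(OCc4ccccc4)cc1OCc4ccccc4)[C@@H]1[C@@H](c2ccc(OCc4ccccc4)cc2)O[C@H]2c3ccc(OCc4ccccc4)cc3O[C@H](c3ccc(OCc4ccccc4)cc3)[C@@H]12 | intermediate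
16 | (2,4-dihydroxyphenyl)[(2S,3S,3aS,4S,9bR)-7-hydroxy-2,4-bis(4-hydroxyphenyl)-2,3,3a,9b-tetrahydro-4H-furo[3,2-c]chromen-3-yl]methanone | O=C(c1ccc(O)cc1O)[C@@H]1[C@@H](c2ccc(O)cc2)O[C@H]2c3ccc(O)cc3O[C@H](c3ccc(O)cc3)[C@@H]12 | intermediate
17 | para-quinone methide: target skeleton with C4 bearing CH=(4-oxocyclohexa-2,5-dien-1-ylidene) in place of 4-hydroxybenzyl, C2 to C5 as in the target (not isolated) | O=C(c1ccc(O)cc1O)[C@H]1[C@H](C=C2C=CC(=O)C=C2)[C@H](c2ccc(O)cc2O)O[C@@H]1c1ccc(O)cc1 | intermediate
18 | (2,4-dihydroxyphenyl)[(2S,3S,4S,5R)-5-(2,4-dihydroxyphenyl)-4-(4-hydroxybenzyl)-2-(4-hydroxyphenyl)oxolan-3-yl]methanone (CNP0181717.3) | O=C(c1ccc(O)cc1O)[C@H]1[C@H](Cc2ccc(O)cc2)[C@H](c2ccc(O)cc2O)O[C@@H]1c1ccc(O)cc1 | target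

## Step count and risks

Total step count: 10.

Longest linear sequence: 8 steps (steps 1, 2, 3, 4, 7, 8, 9, 10). Steps 5 and 6 form the convergent branch.

**Steps most likely to fail**

**Step 10 (Proposed new method).**
- What may go wrong:
  - Pyran opening may be slower than borohydride attack on the ketone.
  - The other phenoxides may expel O1 from C5 or C2, leading to over-reduction or to erosion of the 4,5-cis relationship once the pyran ring no longer holds C5.
- Fallback: opening and reduction are separated, using the known thiol capture of flavan-derived quinone methides.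
  - Starting from 16, phenylmethanethiol in degassed aqueous NaOH at pH 12 (rt to 40 °C) should give the ring-opened benzylic sulfide F1. Its epimer mixture at the sulfur-bearing carbon is of no consequence.
  - Desulfurisation with acetone-deactivated Raney Ni in EtOH at rt then returns to the route at 18.

**Step 7.**
- What may go wrong:
  - closure through the wrong carbonyl oxygen;
  - hydrogen abstraction from C2–H of the flavene followed by oxidation towards the flavylium ion;
  - capture of the C5 cation by methanol;
  - poor facial selectivity at C4.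
- Fallback: the diketone is replaced by a β-keto ester, in which only the ketone oxygen can close, and the aroyl group is attached afterwards.
  - Starting from 10, the lithium enolate of ethyl acetate (LiHMDS, THF, −78 °C) should give ethyl 3-[4-(benzyloxy)phenyl]-3-oxopropanoate F2.
  - F2 is annulated with 7 in the same ferrocene-mediated cell to the ethyl dihydrofurochromene-3-carboxylate F3.
  - Me(MeO)NH·HCl with i-PrMgCl (THF, −20 to 0 °C) converts F3 into the N-methoxy-N-methylamide F4.
  - Separately, 4-bromoresorcinol is benzylated (BnBr, K2CO3, DMF) to 2,4-bis(benzyloxy)-1-bromobenzene F5.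
  - F5 is lithiated (n-BuLi, THF, −78 °C) to [2,4-bis(benzyloxy)phenyl]lithium F6.
  - Addition of F6 to F4 returns to the route at 12.

**Step 8.**
- What may go wrong:
  - no hydride transfer to the fully substituted C2;
  - competing 1,2-reduction of the aryl ketone;
  - β-elimination of O1 from the copper enolate, with onward reduction of the opened enone.
- Fallback: hydride conjugate addition is replaced by heterogeneous syn-hydrogenation on a metal with little hydrogenolysis activity.
  - Starting from 12, H2 (4–5 atm) over 5% Rh/Al2O3 in EtOAc at rt should add both hydrogens from the convex face. This returns to the route at 14.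
  - 14 is then equilibrated to 15 with K2CO3 in MeOH–THF as in step 8.
  - This detour makes no compound outside the list (line F0).

## Further compounds

F1 | step 10 | (2,4-dihydroxyphenyl)[(2S,3S,4S,5R)-4-[(benzylsulfanyl)(4-hydroxyphenyl)methyl]-5-(2,4-dihydroxyphenyl)-2-(4-hydroxyphenyl)oxolan-3-yl]methanone (epimers at the sulfur-bearing carbon; ring descriptors denote the spatial arrangement of 18) | O=C(c1ccc(O)cc1O)[C@H]1[C@H](C(SCc2ccccc2)c2ccc(O)cc2)[C@H](c2ccc(O)cc2O)O[C@@H]1c1ccc(O)cc1
F2 | step 7 | ethyl 3-[4-(benzyloxy)phenyl]-3-oxopropanoate | CCOC(=O)CC(=O)c1ccc(OCc2ccccc2)cc1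
F3 | step 7 | ethyl (3aR,4S,9bR)-7-(benzyloxy)-2,4-bis[4-(benzyloxy)phenyl]-3a,9b-dihydro-4H-furo[3,2-c]chromene-3-carboxylate | CCOC(=O)C1=C(c2ccc(OCc4ccccc4)cc2)O[C@H]2c3ccc(OCc4ccccc4)cc3O[C@H](c3ccc(OCc4ccccc4)cc3)[C@@H]12
F4 | step 7 | (3aR,4S,9bR)-7-(benzyloxy)-2,4-bis[4-(benzyloxy)phenyl]-N-methoxy-N-methyl-3a,9b-dihydro-4H-furo[3,2-c]chromene-3-carboxamide | CON(C)C(=O)C1=C(c2ccc(OCc4ccccc4)cc2)O[C@H]2c3ccc(OCc4ccccc4)cc3O[C@H](c3ccc(OCc4ccccc4)cc3)[C@@H]12
F5 | step 7 | 2,4-bis(benzyloxy)-1-bromobenzene | Brc1ccc(OCc2ccccc2)cc1OCc1ccccc1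
F6 | step 7 | [2,4-bis(benzyloxy)phenyl]lithium | [Li]c1ccc(OCc2ccccc2)cc1OCc1ccccc1
F0 | step 8 | none | none
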